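Eudesmane numbering is used for positions: ring A = C1–C5 and C10; ring B = C5–C10; C11(=C13H2)–C12O2Me on C7; C14 on C10; C15 on C4.
Retrosynthesis cuts, in order: the C5–OOH bond (Schenck ene retron, back to a C4=C5 alkene), the C3 ester, the C11–C12 bond (alkyne hydroesterification), C4=C5 and C1–C10 (Robinson annulation), and last C9–C10 and C6–C7 of ring B.
Forward: ring B is made first, in one operation, from a β-keto ester (C6–C5–C10 with C14) and an enynal (C7–C8–C9 with C11≡C13); ring A is then fused on with ethyl vinyl ketone and the periphery is adjusted.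
Enabling feature: C5 is a latent ketone (the C4=C5 alkene is its aldol retron), so C6 and C10 are its two α-carbons; C7 is then the β-carbon and C9 the carbonyl carbon of an enal, and the alkyne on C7 is the acrylate at a lower oxidation level (the C9=C10 double bond and the alkyne are temporary and are removed in steps 3 and 6).
Stereochemistry: C7 from the prolinol silyl ether catalyst in the key step; C10 from a chiral 1-phenylethylamine imine; C3 by Luche reduction (3β) then Mitsunobu inversion (3α); C5 by α-face attack of singlet oxygen, anti to the C10 methyl.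

Key step: step 2

Step 1
Reactants: 1 3-(trimethylsilyl)prop-2-ynal; 2 (triphenylphosphoranylidene)acetaldehyde
Product: 3 (2E)-5-(trimethylsilyl)pent-2-en-4-ynal
Conditions: 2 (1.05 equiv), CH2Cl2, 0 → 25 °C
Reagents that add atoms: none
Why: Wittig olefination with the stabilised formyl ylide should give the (E)-enal, and ynal 1 is more electrophilic than the product enal, so a second homologation should be slow.

Step 2
Reactants: 3 (2E)-5-(trimethylsilyl)pent-2-en-4-ynal; 4 tert-butyl 3-oxopentanoate
Product: 7 (5R)-2-methyl-5-[(trimethylsilyl)ethynyl]cyclohex-2-en-1-one, via Michael adduct aldehyde 5 (not isolated), via cyclohexenone tert-butyl ester 6 (not isolated)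
Conditions: (S)-2-[diphenyl(trimethylsilyloxy)methyl]pyrrolidine (10 mol%), PhCO2H (10 mol%), toluene, 0 → 25 °C; then TsOH·H2O (20 mol%), toluene, 80 °C
Reagents that add atoms: none
Why: The secondary amine condenses with enal 3 to an (E)-iminium ion, and C2 of β-keto ester 4 (C6 of the target) adds to its β-carbon (C7) on the face away from the diphenyl(silyloxy)methyl group; the silyl cap on the alkyne terminus should keep the addition 1,4 and not 1,6. After release of the aldehyde, TsOH should drive the aldol condensation of the ethyl-ketone methylene (C10) onto the aldehyde carbon (C9), a 6-(enolendo)-exo-trig closure that makes ring B, and then cleave the tert-butyl ester with loss of CO2. The closest known reaction type is the prolinol-silyl-ether-catalysed Michael addition of β-keto esters to enals followed by acid-mediated aldol condensation and decarboxylation to 5-substituted cyclohex-2-enones. The only new stereocentre that survives is C7, set as (R) under catalyst control; the epimeric ester-bearing carbon is lost on decarboxylation. Site selectivity is secured by the substrate: only the doubly activated C6 is nucleophilic under amine catalysis, and only the C10 methylene can reach C9 in a six-membered ring, since closure from C6 would give a four-membered ring.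

Step 3
Reactants: 7 (5R)-2-methyl-5-[(trimethylsilyl)ethynyl]cyclohex-2-en-1-one
Product: 8 (5R)-2-methyl-5-[(trimethylsilyl)ethynyl]cyclohexan-1-one (both C2 epimers)
Conditions: LiBH(s-Bu)3 (1.05 equiv), THF, −78 °C; then AcOH
Reagents that add atoms: none
Why: Conjugate (1,4) hydride reduction of a β-unsubstituted cyclohexenone by the bulky trialkylborohydride, with protonation of the enolate on quench; the C2 configuration does not matter because step 4 passes through the enamine, and the silylalkyne and C7 are untouched.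

Step 4
Reactants: 8 (5R)-2-methyl-5-[(trimethylsilyl)ethynyl]cyclohexan-1-one; 9 (R)-1-phenylethylamine; 10 pent-1-en-3-one (ethyl vinyl ketone)
Product: 13 (2S,5R)-2-methyl-2-(3-oxopentyl)-5-[(trimethylsilyl)ethynyl]cyclohexan-1-one, via ketimine 11 (not isolated), via Michael adduct ketimine 12 (not isolated)
Conditions: 9 (1.1 equiv), TsOH·H2O (1 mol%), toluene, reflux, Dean–Stark; concentrate; 10 (1.5 equiv), THF, 40 °C; then 10% aq AcOH, 25 °C
Reagents that add atoms: water, O
Why: Michael addition of a chiral imine through its more substituted secondary enamine tautomer (first stage of a Robinson annulation): the enone should be taken up in a compact aza-ene-like transition state on the enamine face anti to the phenyl group of the (R)-1-phenylethyl unit, which sets the quaternary C10 as (S) with the methyl cis to the C7 alkynyl group (the small linear alkynyl group gives little opposing substrate bias), and aqueous acid then hydrolyses the imine.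

Step 5
Reactants: 13 (2S,5R)-2-methyl-2-(3-oxopentyl)-5-[(trimethylsilyl)ethynyl]cyclohexan-1-one
Product: 14 (4aS,7R)-7-ethynyl-1,4a-dimethyl-4,4a,5,6,7,8-hexahydronaphthalen-2(3H)-one
Conditions: NaOMe (0.3 equiv), MeOH, 25 → 60 °C
Reagents that add atoms: none
Why: Intramolecular aldol condensation (second stage of the Robinson annulation: 6-(enolendo)-exo-trig attack of C4 on the C5 ketone, then dehydration to the tetrasubstituted enone) with methanolysis of the alkynyl C–Si bond in the same pot; C7 and C10 cannot epimerise under these conditions.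

Step 6
Reactants: 14 (4aS,7R)-7-ethynyl-1,4a-dimethyl-4,4a,5,6,7,8-hexahydronaphthalen-2(3H)-one
Product: 15 methyl 2-[(2R,4aS)-4a,8-dimethyl-7-oxo-1,2,3,4,4a,5,6,7-octahydronaphthalen-2-yl]prop-2-enoate
Conditions: Pd(OAc)2 (2 mol%), 2-(diphenylphosphino)pyridine (8 mol%), MeSO3H (8 mol%), CO (20 bar), MeOH, 50 °C
Reagents that add atoms: carbon monoxide, [C-]#[O+]; methanol, CO
Why: Palladium-catalysed Markovnikov hydroesterification (methoxycarbonylation) of a terminal alkyne: with the pyridylphosphine ligand and acid, a cationic divalent palladium species should place the CO2Me group on the internal alkyne carbon and hydrogen on the terminus, giving the 2-substituted acrylate directly without touching the enone or the stereocentres.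

Step 7
Reactants: 15 methyl 2-[(2R,4aS)-4a,8-dimethyl-7-oxo-1,2,3,4,4a,5,6,7-octahydronaphthalen-2-yl]prop-2-enoate
Product: 16 methyl 2-[(2R,4aS,7S)-7-hydroxy-4a,8-dimethyl-1,2,3,4,4a,5,6,7-octahydronaphthalen-2-yl]prop-2-enoate
Conditions: NaBH4 (1.0 equiv), CeCl3·7H2O (1.0 equiv), MeOH, −78 → −20 °C
Reagents that add atoms: none
Why: Luche reduction (1,2-selective for the enone carbonyl over the conjugated ester): hydride should add axially on the α-face of the ring A half-chair, anti to the axial C10 methyl, to give the pseudo-equatorial 3β-alcohol.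

Step 8
Reactants: 16 methyl 2-[(2R,4aS,7S)-7-hydroxy-4a,8-dimethyl-1,2,3,4,4a,5,6,7-octahydronaphthalen-2-yl]prop-2-enoate; 17 angelic acid, (2Z)-2-methylbut-2-enoic acid
Product: 18 methyl 2-[(2R,4aS,7R)-4a,8-dimethyl-7-{[(2Z)-2-methylbut-2-enoyl]oxy}-1,2,3,4,4a,5,6,7-octahydronaphthalen-2-yl]prop-2-enoate
Conditions: 17 (1.5 equiv), PPh3 (1.5 equiv), DIAD (1.5 equiv), toluene, 0 → 25 °C
Reagents that add atoms: none
Why: Mitsunobu esterification with SN2 inversion at C3 should turn the 3β-alcohol into the axial 3α-angelate; SN2′ attack is disfavoured because C5 is fully substituted, and the cold neutral conditions should preserve the (Z)-alkene of the acid.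

Step 9
Reactants: 18 methyl 2-[(2R,4aS,7R)-4a,8-dimethyl-7-{[(2Z)-2-methylbut-2-enoyl]oxy}-1,2,3,4,4a,5,6,7-octahydronaphthalen-2-yl]prop-2-enoate
Product: 19 methyl 2-[(2R,4aS,7R,8aS)-8a-hydroperoxy-4a-methyl-8-methylidene-7-{[(2Z)-2-methylbut-2-enoyl]oxy}decahydronaphthalen-2-yl]prop-2-enoate
Conditions: O2, visible light, tetraphenylporphyrin (0.5 mol%), CH2Cl2, −20 °C
Reagents that add atoms: dioxygen, O=O
Why: Schenck ene reaction: singlet oxygen should attack the tetrasubstituted C4=C5 alkene on the α-face (anti to the axial C10 methyl), bond to C5 and take a hydrogen from the C15 methyl, so that the double bond moves to C4=C15 and C5 becomes (S); the 3β-hydrogen lies on the opposite face, and the electron-poor acrylate and angelate alkenes do not react with singlet oxygen.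

Compound list
1 | 3-(trimethylsilyl)prop-2-ynal | C[Si](C)(C)C#CC=O | starting material
2 | (triphenylphosphoranylidene)acetaldehyde | O=CC=P(c1ccccc1)(c1ccccc1)c1ccccc1 | starting material
3 | (2E)-5-(trimethylsilyl)pent-2-en-4-ynal | C[Si](C)(C)C#C/C=C/C=O | intermediate
4 | tert-butyl 3-oxopentanoate | CCC(=O)CC(=O)OC(C)(C)C | starting material
5 | tert-butyl (3R)-3-(2-oxoethyl)-2-propanoyl-5-(trimethylsilyl)pent-4-ynoate (C2 epimers) | C[Si](C)(C)C#C[C@H](CC=O)C(C(=O)CC)C(=O)OC(C)(C)C | intermediate
6 | tert-butyl (6R)-3-methyl-2-oxo-6-[(trimethylsilyl)ethynyl]cyclohex-3-ene-1-carboxylate (C1 epimers) | C[Si](C)(C)C#C[C@@H]1CC=C(C)C(=O)C1C(=O)OC(C)(C)C | intermediate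
7 | (5R)-2-methyl-5-[(trimethylsilyl)ethynyl]cyclohex-2-en-1-one | C[Si](C)(C)C#C[C@@H]1CC=C(C)C(=O)C1 | intermediate
8 | (5R)-2-methyl-5-[(trimethylsilyl)ethynyl]cyclohexan-1-one (C2 epimers) | C[Si](C)(C)C#C[C@@H]1CCC(C)C(=O)C1 | intermediate
9 | (R)-1-phenylethylamine | C[C@@H](N)c1ccccc1 | starting material
10 | pent-1-en-3-one (ethyl vinyl ketone) | C=CC(=O)CC | starting material
11 | (5R)-2-methyl-N-[(1R)-1-phenylethyl]-5-[(trimethylsilyl)ethynyl]cyclohexan-1-imine (C2 epimers) | C[Si](C)(C)C#C[C@@H]1CCC(C)C(=N[C@H](C)c2ccccc2)C1 | intermediate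
12 | (2S,5R)-2-methyl-2-(3-oxopentyl)-N-[(1R)-1-phenylethyl]-5-[(trimethylsilyl)ethynyl]cyclohexan-1-imine | C[Si](C)(C)C#C[C@@H]1CC[C@@](C)(CCC(=O)CC)C(=N[C@H](C)c2ccccc2)C1 | intermediate
13 | (2S,5R)-2-methyl-2-(3-oxopentyl)-5-[(trimethylsilyl)ethynyl]cyclohexan-1-one | C[Si](C)(C)C#C[C@@H]1CC[C@@](C)(CCC(=O)CC)C(=O)C1 | intermediate
14 | (4aS,7R)-7-ethynyl-1,4a-dimethyl-4,4a,5,6,7,8-hexahydronaphthalen-2(3H)-one | C#C[C@@H]1CC[C@@]2(C)CCC(=O)C(C)=C2C1 | intermediate
15 | methyl 2-[(2R,4aS)-4a,8-dimethyl-7-oxo-1,2,3,4,4a,5,6,7-octahydronaphthalen-2-yl]prop-2-enoate | C=C(C(=O)OC)[C@@H]1CC[C@@]2(C)CCC(=O)C(C)=C2C1 | intermediate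
16 | methyl 2-[(2R,4aS,7S)-7-hydroxy-4a,8-dimethyl-1,2,3,4,4a,5,6,7-octahydronaphthalen-2-yl]prop-2-enoate | C=C(C(=O)OC)[C@@H]1CC[C@@]2(C)CC[C@H](O)C(C)=C2C1 | intermediate
17 | angelic acid, (2Z)-2-methylbut-2-enoic acid | C/C=C(/C)C(=O)O | starting material
18 | methyl 2-[(2R,4aS,7R)-4a,8-dimethyl-7-{[(2Z)-2-methylbut-2-enoyl]oxy}-1,2,3,4,4a,5,6,7-octahydronaphthalen-2-yl]prop-2-enoate | C=C(C(=O)OC)[C@@H]1CC[C@@]2(C)CC[C@@H](OC(=O)/C(C)=C\C)C(C)=C2C1 | intermediate
19 | methyl 2-[(2R,4aS,7R,8aS)-8a-hydroperoxy-4a-methyl-8-methylidene-7-{[(2Z)-2-methylbut-2-enoyl]oxy}decahydronaphthalen-2-yl]prop-2-enoate | C=C(C(=O)OC)[C@@H]1CC[C@@]2(C)CC[C@@H](OC(=O)/C(C)=C\C)C(=C)[C@]2(OO)C1 | target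

Total step count: 9. Longest linear sequence: 9 steps (1 → 19).

Steps most likely to fail

Step 9. Singlet oxygen may attack the β-face, or bond to C4 and abstract the axial C6 hydrogen, because the axial 3α-ester crowds the α-face next to C4 and C5. The fallback moves the ene reaction ahead of the C3 inversion; it sets out from 16 and comes back at 19. Alcohol 16 is silylated (TBSOTf, 2,6-lutidine) to the 3β-tert-butyldimethylsilyl ether F3. Photooxygenation under the conditions of step 9, now on an alkene whose α-face carries no axial substituent, should give the 5α-hydroperoxide F4. The hydroperoxide is capped with 2-methoxypropene and PPTS as the 2-methoxypropan-2-yl peroxyketal F5, and Bu4NF frees the 3β-alcohol F6. Mitsunobu reaction with 17 gives the 3α-angelate peroxyketal F7, and AcOH/H2O/THF then releases 19.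

Step 8. The activated allylic alcohol may eliminate to a diene, or the angelate may isomerise from (Z) to (E). The fallback sets the 3α-configuration by reagent-controlled reduction and acylates with retention; it sets out from 15 and comes back at 18. Corey–Bakshi–Shibata reduction of enone 15 ((S)-2-methyl-CBS-oxazaborolidine, catecholborane, toluene, −78 °C) should give the 3α-alcohol F1. This is acylated in a Yamaguchi-type esterification with the mixed anhydride of 17 and 2,4,6-trichlorobenzoyl chloride (Et3N; then toluene, 80 °C, no nucleophilic catalyst) to give 18.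

Step 6. Insertion at the α-branched alkyne may go anti-Markovnikov and give the linear (E)-alkenoate, or turnover may be slow. The fallback separates the regiochemistry from the carbonylation; it sets out from 14 and comes back at 15. Markovnikov hydroiodination of 14 (NaI, Me3SiCl, H2O, MeCN) should give the 2-iodoalkene F2, which is methoxycarbonylated as a vinyl iodide (Pd(OAc)2, PPh3, CO, MeOH, K2CO3) to 15.

Further compounds
F1 | step 8 | methyl 2-[(2R,4aS,7R)-7-hydroxy-4a,8-dimethyl-1,2,3,4,4a,5,6,7-octahydronaphthalen-2-yl]prop-2-enoate | C=C(C(=O)OC)[C@@H]1CC[C@@]2(C)CC[C@@H](O)C(C)=C2C1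
F2 | step 6 | (4aS,7R)-7-(1-iodoethenyl)-1,4a-dimethyl-4,4a,5,6,7,8-hexahydronaphthalen-2(3H)-one | C=C(I)[C@@H]1CC[C@@]2(C)CCC(=O)C(C)=C2C1
F3 | step 9 | methyl 2-[(2R,4aS,7S)-7-{[tert-butyl(dimethyl)silyl]oxy}-4a,8-dimethyl-1,2,3,4,4a,5,6,7-octahydronaphthalen-2-yl]prop-2-enoate | C=C(C(=O)OC)[C@@H]1CC[C@@]2(C)CC[C@H](O[Si](C)(C)C(C)(C)C)C(C)=C2C1
F4 | step 9 | methyl 2-[(2R,4aS,7S,8aS)-7-{[tert-butyl(dimethyl)silyl]oxy}-8a-hydroperoxy-4a-methyl-8-methylidenedecahydronaphthalen-2-yl]prop-2-enoate | C=C(C(=O)OC)[C@@H]1CC[C@@]2(C)CC[C@H](O[Si](C)(C)C(C)(C)C)C(=C)[C@]2(OO)C1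
F5 | step 9 | methyl 2-[(2R,4aS,7S,8aS)-7-{[tert-butyl(dimethyl)silyl]oxy}-8a-[(2-methoxypropan-2-yl)peroxy]-4a-methyl-8-methylidenedecahydronaphthalen-2-yl]prop-2-enoate | C=C(C(=O)OC)[C@@H]1CC[C@@]2(C)CC[C@H](O[Si](C)(C)C(C)(C)C)C(=C)[C@]2(OOC(C)(C)OC)C1
F6 | step 9 | methyl 2-[(2R,4aS,7S,8aS)-7-hydroxy-8a-[(2-methoxypropan-2-yl)peroxy]-4a-methyl-8-methylidenedecahydronaphthalen-2-yl]prop-2-enoate | C=C(C(=O)OC)[C@@H]1CC[C@@]2(C)CC[C@H](O)C(=C)[C@]2(OOC(C)(C)OC)C1
F7 | step 9 | methyl 2-[(2R,4aS,7R,8aS)-8a-[(2-methoxypropan-2-yl)peroxy]-4a-methyl-8-methylidene-7-{[(2Z)-2-methylbut-2-enoyl]oxy}decahydronaphthalen-2-yl]prop-2-enoate | C=C(C(=O)OC)[C@@H]1CC[C@@]2(C)CC[C@@H](OC(=O)/C(C)=C\C)C(=C)[C@]2(OOC(C)(C)OC)C1
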